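**Plan**
- Retrosynthesis: the benzyl ether is cut last. Ring C is opened at O1-C2 to a 2-hydroxyaryl ynone, with C4 taken back to a silyl-protected carbinol. Ring A is cut at C8a-C4a, C5-C6 and C8-C8a into 2,3,4-trimethoxycyclobutenone and a 1-methoxyalkyne. The diyne is cut at C4-C4a (acetylide plus ynal) and at C2-C1' (aryl iodide plus propargyl alcohol).
- Forward: ring B comes in with the iodide, and Sonogashira coupling and acetylide addition join the open chain. Ring A arises first, by benzannulation, and ring C second, by amine-promoted 6-endo closure of O1-C2. Debenzylation ends the route.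
- Enabling feature: ring A bears oxygen on the five contiguous carbons C5, C6, C7, C8 and C8a and carbon only on C4a. This is the pattern formed when a trimethoxyvinylketene (C6, C7, C8 and ketene carbon C8a) joins a methoxyalkyne (C5, C4a).
- Stereochemistry: the target has no stereocenter. The carbinol carbon C4 is carried as a racemate and ends as the ketone.

Key step: step 7

Remark: C4 of 10 and 11, the carbinol carbon of 7, 8 and 13 to 17, and the extra ring center of 13 and 15 form without control (racemates or diastereomer mixtures); all are erased by step 9 at the latest, so their SMILES carry no stereodescriptors.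

**Route**

Step 1
Reactants: 1 1-(benzyloxy)-4-iodobenzene; 2 prop-2-yn-1-ol
Product: 3 3-[4-(benzyloxy)phenyl]prop-2-yn-1-ol
Conditions: PdCl2(PPh3)2 (2 mol %), CuI (4 mol %), Et3N, THF, rt
Reagents that add atoms: none
Why: Sonogashira coupling of an aryl iodide with a terminal alkyne runs at room temperature, and neither the free primary alcohol nor the benzyl ether interferes.

Step 2
Reactants: 3 3-[4-(benzyloxy)phenyl]prop-2-yn-1-ol
Product: 4 3-[4-(benzyloxy)phenyl]prop-2-ynal
Conditions: activated MnO2 (15 equiv), CH2Cl2, rt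
Reagents that add atoms: none
Why: Activated MnO2 oxidizes propargylic alcohols selectively to ynals and leaves the alkyne and the benzyl ether untouched.

Step 3
Reactants: 5 2-chloro-1,1-dimethoxyethane (chloroacetaldehyde dimethyl acetal); 4 3-[4-(benzyloxy)phenyl]prop-2-ynal
Product: 7 5-[4-(benzyloxy)phenyl]-1-methoxypenta-1,4-diyn-3-ol, via lithium methoxyacetylide 6 (not isolated)
Conditions: 5 (1.3 equiv), LiNEt2 (3.9 equiv, from n-BuLi and Et2NH), THF, 0 °C; then 4, −78 °C; pH 7 NaH2PO4/Na2HPO4 buffer
Reagents that add atoms: none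
Why: Two base-induced eliminations from the chloroacetal (methanol, then HCl) and a final deprotonation give LiC≡COMe, whose 1,2-addition to the ynal at −78 °C should outrun conjugate addition of the amine, and the neutral quench spares the acid-labile ynol ether (the new carbinol center is racemic and is oxidized away later).

Step 4
Reactants: 7 5-[4-(benzyloxy)phenyl]-1-methoxypenta-1,4-diyn-3-ol
Product: 8 {[5-(4-benzyloxyphenyl)-1-methoxypenta-1,4-diyn-3-yl]oxy}(tert-butyl)dimethylsilane
Conditions: TBSCl, imidazole, DMF, 0 °C to rt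
Reagents that add atoms: tert-butyldimethylsilyl chloride, CC(C)(C)[Si](C)(C)Cl
Why: Imidazole-promoted silylation of a secondary alcohol is run under basic conditions that the ynol ether tolerates, and the silyl ether masks the carbinol against the ketenes of step 7.

Step 5
Reactants: 9 dimethyl squarate (3,4-dimethoxycyclobut-3-ene-1,2-dione)
Product: 10 4-hydroxy-2,3-dimethoxycyclobut-2-en-1-one
Conditions: LiAlH(O-t-Bu)3 (1.05 equiv), THF, −78 °C; aqueous potassium sodium tartrate
Reagents that add atoms: none
Why: The bulky, mild hydride adds once in the 1,2-sense to one of the two equivalent carbonyl groups, a reduction known for dialkyl squarates, and stops at the hydroxycyclobutenone.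

Step 6
Reactants: 10 4-hydroxy-2,3-dimethoxycyclobut-2-en-1-one
Product: 11 2,3,4-trimethoxycyclobut-2-en-1-one
Conditions: MeI (10 equiv), Ag2O (1.5 equiv), 4 Å molecular sieves, CH2Cl2, rt, dark
Reagents that add atoms: iodomethane, CI
Why: Purdie methylation etherifies the secondary alcohol under neutral conditions, avoiding the acid-triggered ionization at C4 that converts such cyclobutenones into semisquarates.

Step 7
Reactants: 11 2,3,4-trimethoxycyclobut-2-en-1-one; 8 {[5-(4-benzyloxyphenyl)-1-methoxypenta-1,4-diyn-3-yl]oxy}(tert-butyl)dimethylsilane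
Product: 16 2-{3-[4-(benzyloxy)phenyl]-1-[(tert-butyldimethylsilyl)oxy]prop-2-yn-1-yl}-3,4,5,6-tetramethoxyphenol, via trimethoxyvinylketene 12 (not isolated), via vinylcyclobutenone adduct 13 (not isolated), via dienylketene 14 (not isolated), via cyclohexadienone tautomer 15 (not isolated)
Conditions: 11 (1.5 equiv), degassed toluene (0.5 M), base-washed sealed tube, 80 °C then 110 °C
Reagents that add atoms: none
Why: Proposed new method: heating should open 11 by conrotatory 4-electron ring opening, with the C4 methoxy group turning outward, to trimethoxyvinylketene 12, whose carbonyl carbon (future C8a) bonds to the nucleophilic ynol ether carbon remote from OMe (C4a) while its α-carbon (C6) bonds to the methoxy-bearing alkyne carbon (C5) in a ketene-alkyne (2+2) cycloaddition that gives vinylcyclobutenone 13. Ring opening of 13 to dienylketene 14 and thermal disrotatory 6-electron electrocyclization then join C8 to C8a, which closes ring A as cyclohexadienone 15, and enolization delivers phenol 16. The closest known reaction type is the Danheiser benzannulation of cyclobutenones with alkoxy- and siloxyalkynes, which places the alkyne oxygen meta to the new hydroxyl as needed here, but a 2,3,4-trialkoxycyclobutenone has not been used as the vinylketene source. No stereocenter is created, and the racemic silyloxy carbon is a spectator. The required regiochemistry follows from the polarization of the ynol ether, and the donor-free aryl alkyne is far less nucleophilic toward ketenes, so the methoxyalkyne should react selectively. The methyl ynol ether cannot lose an alkene by retro-ene fragmentation at these temperatures, the silyl ether shields the carbinol from acylation by the ketenes, and the excess of cheap 11 compensates for reversible reclosure of 12.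

Step 8
Reactants: 16 2-{3-[4-(benzyloxy)phenyl]-1-[(tert-butyldimethylsilyl)oxy]prop-2-yn-1-yl}-3,4,5,6-tetramethoxyphenol
Product: 17 2-{3-[4-(benzyloxy)phenyl]-1-hydroxyprop-2-yn-1-yl}-3,4,5,6-tetramethoxyphenol
Conditions: TBAF (1.2 equiv), AcOH (1.2 equiv), THF, 0 °C
Reagents that add atoms: none
Why: Fluoride cleaves the secondary silyl ether, and the acetic acid buffer keeps the medium near neutral so that the propargylic carbinol is not isomerized and the phenol is not left as a free phenoxide.

Step 9
Reactants: 17 2-{3-[4-(benzyloxy)phenyl]-1-hydroxyprop-2-yn-1-yl}-3,4,5,6-tetramethoxyphenol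
Product: 18 3-[4-(benzyloxy)phenyl]-1-(2-hydroxy-3,4,5,6-tetramethoxyphenyl)prop-2-yn-1-one
Conditions: activated MnO2 (15 equiv), CH2Cl2, rt, short contact time
Reagents that add atoms: none
Why: The carbinol is both benzylic and propargylic and should be oxidized quickly by MnO2, the usual way to 2-hydroxyaryl ynones, and the new carbonyl group then ties up the phenol by hydrogen bonding.

Step 10
Reactants: 18 3-[4-(benzyloxy)phenyl]-1-(2-hydroxy-3,4,5,6-tetramethoxyphenyl)prop-2-yn-1-one
Product: 20 2-[4-(benzyloxy)phenyl]-5,6,7,8-tetramethoxy-4H-chromen-4-one, via enaminone 19 (not isolated)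
Conditions: Et2NH (3 equiv), EtOH, rt to 50 °C
Reagents that add atoms: none
Why: Conjugate addition of the secondary amine to the ynone gives enaminone 19, and addition-elimination by the ortho phenol at C2 (6-endo closure of ring C with loss of Et2NH) gives the chromone, a pathway that avoids the 5-exo closure to an aurone seen with carbonate bases.

Step 11
Reactants: 20 2-[4-(benzyloxy)phenyl]-5,6,7,8-tetramethoxy-4H-chromen-4-one
Product: 21 2-(4-hydroxyphenyl)-5,6,7,8-tetramethoxy-4H-chromen-4-one (4'-hydroxy-5,6,7,8-tetramethoxyflavone)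
Conditions: H2 (1 atm), 10% Pd/C, EtOAc/MeOH, rt
Reagents that add atoms: none
Why: Hydrogenolysis of an aryl benzyl ether over Pd/C at atmospheric pressure is faster than reduction of the vinylogous ester double bond of the flavone and does not touch the methyl ethers.

**Compound list**
1 | 1-(benzyloxy)-4-iodobenzene | Ic1ccc(OCc2ccccc2)cc1 | starting material
2 | prop-2-yn-1-ol | C#CCO | starting material
3 | 3-[4-(benzyloxy)phenyl]prop-2-yn-1-ol | OCC#Cc1ccc(OCc2ccccc2)cc1 | intermediate
4 | 3-[4-(benzyloxy)phenyl]prop-2-ynal | O=CC#Cc1ccc(OCc2ccccc2)cc1 | intermediate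
5 | 2-chloro-1,1-dimethoxyethane (chloroacetaldehyde dimethyl acetal) | COC(CCl)OC | starting material
6 | lithium methoxyacetylide, LiC≡COMe (formed in the flask) | [Li]C#COC | intermediate
7 | 5-[4-(benzyloxy)phenyl]-1-methoxypenta-1,4-diyn-3-ol (racemic) | COC#CC(O)C#Cc1ccc(OCc2ccccc2)cc1 | intermediate
8 | {[5-(4-benzyloxyphenyl)-1-methoxypenta-1,4-diyn-3-yl]oxy}(tert-butyl)dimethylsilane (racemic) | COC#CC(O[Si](C)(C)C(C)(C)C)C#Cc1ccc(OCc2ccccc2)cc1 | intermediate
9 | dimethyl squarate (3,4-dimethoxycyclobut-3-ene-1,2-dione) | COC1=C(OC)C(=O)C1=O | starting material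
10 | 4-hydroxy-2,3-dimethoxycyclobut-2-en-1-one (racemic) | COC1=C(OC)C(O)C1=O | intermediate
11 | 2,3,4-trimethoxycyclobut-2-en-1-one (racemic) | COC1C(=O)C(OC)=C1OC | intermediate
12 | (Z)-2,3,4-trimethoxybuta-1,3-dien-1-one (trimethoxyvinylketene, formed in the flask) | O=C=C(OC)/C(OC)=C/OC | intermediate
13 | 2-{3-[4-(benzyloxy)phenyl]-1-[(tert-butyldimethylsilyl)oxy]prop-2-yn-1-yl}-4-[(Z)-1,2-dimethoxyethenyl]-3,4-dimethoxycyclobut-2-en-1-one (diastereomer mixture, formed in the flask) | O=C1C(C(O[Si](C)(C)C(C)(C)C)C#Cc2ccc(OCc3ccccc3)cc2)=C(OC)C1(OC)/C(OC)=C/OC | intermediate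
14 | (3Z,5Z)-2-{3-[4-(benzyloxy)phenyl]-1-[(tert-butyldimethylsilyl)oxy]prop-2-yn-1-yl}-3,4,5,6-tetramethoxyhexa-1,3,5-trien-1-one (dienylketene, formed in the flask) | O=C=C(C(O[Si](C)(C)C(C)(C)C)C#Cc1ccc(OCc2ccccc2)cc1)/C(OC)=C(OC)\C(OC)=C\OC | intermediate
15 | 2-{3-[4-(benzyloxy)phenyl]-1-[(tert-butyldimethylsilyl)oxy]prop-2-yn-1-yl}-3,4,5,6-tetramethoxycyclohexa-2,4-dien-1-one (diastereomer mixture, formed in the flask) | O=C1C(C(O[Si](C)(C)C(C)(C)C)C#Cc2ccc(OCc3ccccc3)cc2)=C(OC)C(OC)=C(OC)C1OC | intermediate
16 | 2-{3-[4-(benzyloxy)phenyl]-1-[(tert-butyldimethylsilyl)oxy]prop-2-yn-1-yl}-3,4,5,6-tetramethoxyphenol (racemic) | COc1c(OC)c(OC)c(C(O[Si](C)(C)C(C)(C)C)C#Cc2ccc(OCc3ccccc3)cc2)c(O)c1OC | intermediate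
17 | 2-{3-[4-(benzyloxy)phenyl]-1-hydroxyprop-2-yn-1-yl}-3,4,5,6-tetramethoxyphenol (racemic) | COc1c(OC)c(OC)c(C(O)C#Cc2ccc(OCc3ccccc3)cc2)c(O)c1OC | intermediate
18 | 3-[4-(benzyloxy)phenyl]-1-(2-hydroxy-3,4,5,6-tetramethoxyphenyl)prop-2-yn-1-one | COc1c(OC)c(OC)c(C(=O)C#Cc2ccc(OCc3ccccc3)cc2)c(O)c1OC | intermediate
19 | 3-[4-(benzyloxy)phenyl]-3-(diethylamino)-1-(2-hydroxy-3,4,5,6-tetramethoxyphenyl)prop-2-en-1-one (double-bond geometry not fixed, formed in the flask) | CCN(CC)C(=CC(=O)c1c(O)c(OC)c(OC)c(OC)c1OC)c1ccc(OCc2ccccc2)cc1 | intermediate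
20 | 2-[4-(benzyloxy)phenyl]-5,6,7,8-tetramethoxy-4H-chromen-4-one | COc1c(OC)c(OC)c2c(=O)cc(-c3ccc(OCc4ccccc4)cc3)oc2c1OC | intermediate
21 | 2-(4-hydroxyphenyl)-5,6,7,8-tetramethoxy-4H-chromen-4-one (4'-hydroxy-5,6,7,8-tetramethoxyflavone) | COc1c(OC)c(OC)c2c(=O)cc(-c3ccc(O)cc3)oc2c1OC | target

**Count and risks**
Total step count: 11. Longest linear sequence: 9 steps (steps 1, 2, 3, 4, 7, 8, 9, 10, 11, from iodide 1).

Step 7 (the proposed new method).
- What may go wrong: the electron-rich trimethoxyvinylketene may be too weak an electrophile for the (2+2) addition and simply reclose or dimerize. The ynol ether may oligomerize or add the product phenol on prolonged heating. Surplus ketene may acylate the phenol, which a short K2CO3/MeOH treatment would reverse. Thermal loss of silanol from the ortho-hydroxybenzylic position is also possible.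
- Fallback (known chemistry only): ring A is made by directed metalation. The fallback sets out from ynal 4 and comes back to the route at ynone 18. Commercial 1,2,3,4-tetramethoxybenzene would be ortho-lithiated (n-BuLi, TMEDA, THF, 0 °C) to (2,3,4,5-tetramethoxyphenyl)lithium F1. Quenching with B(OMe)3 would give dimethyl (2,3,4,5-tetramethoxyphenyl)boronate F2, and oxidation in the same flask (H2O2, aqueous NaOH) would give 2,3,4,5-tetramethoxyphenol F3. Protection (MOMCl, i-Pr2NEt, CH2Cl2) should give 1,2,3,4-tetramethoxy-5-(methoxymethoxy)benzene F4. Its only ring hydrogen lies between the acetal oxygen and a methoxy group, so n-BuLi in THF at 0 °C should give [2,3,4,5-tetramethoxy-6-(methoxymethoxy)phenyl]lithium F5. Addition to 4 at −78 °C would give 3-[4-(benzyloxy)phenyl]-1-[2,3,4,5-tetramethoxy-6-(methoxymethoxy)phenyl]prop-2-yn-1-ol F6. MnO2 oxidation, with no free phenol present, would give 3-[4-(benzyloxy)phenyl]-1-[2,3,4,5-tetramethoxy-6-(methoxymethoxy)phenyl]prop-2-yn-1-one F7. Brief treatment with HCl in MeOH at 0 °C should remove the acetal and give 18, from which steps 10 and 11 follow unchanged.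

Step 9.
- What may go wrong: over-oxidation of the very electron-rich, para-methoxylated free phenol (oxidative demethylation toward a quinone, phenoxyl coupling) may compete with carbinol oxidation. The ortho-hydroxybenzylic, propargylic carbinol may also ionize with loss of water on the oxide surface or on silica.
- Fallback: the phenol is masked before the carbinol is unveiled and oxidized. The fallback sets out from 16 and comes back at 20. Acetylation (Ac2O, DMAP, pyridine) should give 2-{3-[4-(benzyloxy)phenyl]-1-[(tert-butyldimethylsilyl)oxy]prop-2-yn-1-yl}-3,4,5,6-tetramethoxyphenyl acetate F8. HF·pyridine in THF/pyridine at 0 °C would cleave the silyl ether to 2-{3-[4-(benzyloxy)phenyl]-1-hydroxyprop-2-yn-1-yl}-3,4,5,6-tetramethoxyphenyl acetate F9, in which the ring is deactivated and quinone methide formation is blocked. Dess-Martin periodinane (NaHCO3, CH2Cl2) should give 2-{3-[4-(benzyloxy)phenyl]prop-2-ynoyl}-3,4,5,6-tetramethoxyphenyl acetate F10. Et2NH in EtOH would then cleave the aryl acetate by aminolysis and add to the ynone, so that enaminone 19 forms and closes to 20.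

Step 6.
- What may go wrong: adventitious acid may ionize the C4 oxygen substituent and lead toward semisquarate-type products. Etherification of the hindered acyloin-type alcohol may also be slow, so that the water-sensitive vinylogous ester hydrolyses or the small, polar product is lost on isolation.
- Fallback: the ether is made by reductive etherification of the carbonyl group instead of reduction and alkylation. The fallback sets out from 9 and comes back at 11. Silyl-triflate-catalysed ketalization (MeOSiMe3, catalytic TMSOTf, CH2Cl2, −78 °C) should give 2,3,4,4-tetramethoxycyclobut-2-en-1-one F11. Ionic hydrogenation (Et3SiH, TMSOTf, CH2Cl2, −78 °C) would then remove one ketal methoxy group. The intermediate cation is symmetric about the C1-C3 axis, so hydride delivery at either terminus gives 11.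

**Further compounds**
F1 | step 7 | (2,3,4,5-tetramethoxyphenyl)lithium | [Li]c1cc(OC)c(OC)c(OC)c1OC
F2 | step 7 | dimethyl (2,3,4,5-tetramethoxyphenyl)boronate | COB(OC)c1cc(OC)c(OC)c(OC)c1OC
F3 | step 7 | 2,3,4,5-tetramethoxyphenol | Oc1cc(OC)c(OC)c(OC)c1OC
F4 | step 7 | 1,2,3,4-tetramethoxy-5-(methoxymethoxy)benzene | COCOc1cc(OC)c(OC)c(OC)c1OC
F5 | step 7 | [2,3,4,5-tetramethoxy-6-(methoxymethoxy)phenyl]lithium | [Li]c1c(OCOC)c(OC)c(OC)c(OC)c1OC
F6 | step 7 | 3-[4-(benzyloxy)phenyl]-1-[2,3,4,5-tetramethoxy-6-(methoxymethoxy)phenyl]prop-2-yn-1-ol | COCOc1c(C(O)C#Cc2ccc(OCc3ccccc3)cc2)c(OC)c(OC)c(OC)c1OC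
F7 | step 7 | 3-[4-(benzyloxy)phenyl]-1-[2,3,4,5-tetramethoxy-6-(methoxymethoxy)phenyl]prop-2-yn-1-one | COCOc1c(C(=O)C#Cc2ccc(OCc3ccccc3)cc2)c(OC)c(OC)c(OC)c1OC
F8 | step 9 | 2-{3-[4-(benzyloxy)phenyl]-1-[(tert-butyldimethylsilyl)oxy]prop-2-yn-1-yl}-3,4,5,6-tetramethoxyphenyl acetate | COc1c(OC)c(OC)c(C(O[Si](C)(C)C(C)(C)C)C#Cc2ccc(OCc3ccccc3)cc2)c(OC(C)=O)c1OC
F9 | step 9 | 2-{3-[4-(benzyloxy)phenyl]-1-hydroxyprop-2-yn-1-yl}-3,4,5,6-tetramethoxyphenyl acetate | COc1c(OC)c(OC)c(C(O)C#Cc2ccc(OCc3ccccc3)cc2)c(OC(C)=O)c1OC
F10 | step 9 | 2-{3-[4-(benzyloxy)phenyl]prop-2-ynoyl}-3,4,5,6-tetramethoxyphenyl acetate | COc1c(OC)c(OC)c(C(=O)C#Cc2ccc(OCc3ccccc3)cc2)c(OC(C)=O)c1OC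
F11 | step 6 | 2,3,4,4-tetramethoxycyclobut-2-en-1-one | COC1=C(OC)C(OC)(OC)C1=O
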